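**Retrosynthetic overview**

- Feature: ring A (C4a, C5, C6, C7, C8, C8a) carries its two oxygens on C7 and C8a (O1) in a 1,3-relationship, so it is a resorcinol and can be carried as cyclohexane-1,3-dione. The acid-labile C7 prenyl ether is then put on as a vinylogous ester before any phenol exists.
- Last disconnection: the C5–C6 unsaturation is removed, so target 14 comes from 5,6-dihydrochromone 13 by dehydrogenation.
- Key disconnection: the pyranone ring is opened at C4–C4a and O1–C2, giving 3-prenyloxycyclohexenone 5 and β-methoxyacryloyl chloride 10, which already bears the aryl group on the future C3.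
- Precursors: 5 from dione 1 via chloro enone 2 and prenol 3; 10 from methyl (3,4-dimethoxyphenyl)acetate 6 via formyl ester 7, methoxyacrylate 8 and acid 9.
- Ring order: the carbocycle of ring A and the dimethoxyphenyl ring are bought; the pyranone ring is closed in step 7; ring A is aromatised in step 8.

Key step: step 7

Assumption: methyl (3,4-dimethoxyphenyl)acetate is taken as a catalogue compound (one Fischer esterification of the acid would supply it otherwise). The enol ethers 8–10 are drawn E, but this geometry has no bearing on the ring closure.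

**Route**

Step 1
Reactants: 1 cyclohexane-1,3-dione
Product: 2 3-chlorocyclohex-2-en-1-one
Conditions: (COCl)2 (1.2 equiv), DMF (cat.), CH2Cl2, 0→23 °C
Reagents that add atoms: oxalyl chloride, ClC(=O)C(Cl)=O
Why: The dione reacts as its enol (a vinylogous acid); the Vilsmeier-type chloroiminium salt from DMF and oxalyl chloride activates the enol oxygen and chloride displaces it by addition–elimination, the standard route to a vinylogous acid chloride.

Step 2
Reactants: 2 3-chlorocyclohex-2-en-1-one; 3 3-methylbut-2-en-1-ol (prenol)
Product: 5 3-(3-methylbut-2-enyloxy)cyclohex-2-en-1-one, via sodium 3-methylbut-2-en-1-olate 4 (not isolated)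
Conditions: NaH, THF, 0 °C; then 2, 0→23 °C
Reagents that add atoms: none
Why: Sodium prenoxide adds to the β-carbon of the chloro enone and chloride is expelled (nucleophilic vinylic substitution by addition–elimination), which installs the prenyl ether without acid and far below the temperature at which this allyl vinyl ether would undergo Claisen rearrangement.

Step 3
Reactants: 6 methyl 2-(3,4-dimethoxyphenyl)acetate
Product: 7 methyl 2-(3,4-dimethoxyphenyl)-3-hydroxyprop-2-enoate (enol of the α-formyl ester)
Conditions: NaH, HCO2Me (excess), THF, 0→23 °C; then cold 1 M HCl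
Reagents that add atoms: methyl formate, COC=O
Why: Crossed Claisen condensation (C-formylation) of the ester enolate with methyl formate, driven by deprotonation of the α-formyl ester, whose hydrogen-bonded enol is set free on cold acidification.

Step 4
Reactants: 7 methyl 2-(3,4-dimethoxyphenyl)-3-hydroxyprop-2-enoate
Product: 8 methyl (E)-2-(3,4-dimethoxyphenyl)-3-methoxyprop-2-enoate
Conditions: Me2SO4, K2CO3, acetone, 23 °C
Reagents that add atoms: dimethyl sulfate, COS(=O)(=O)OC
Why: The potassium enolate is alkylated at oxygen by the hard electrophile dimethyl sulfate (Williamson-type O-alkylation), which should give mainly the E enol ether with OMe trans to the ester, as is usual for β-methoxyacrylates.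

Step 5
Reactants: 8 methyl (E)-2-(3,4-dimethoxyphenyl)-3-methoxyprop-2-enoate
Product: 9 (E)-2-(3,4-dimethoxyphenyl)-3-methoxyprop-2-enoic acid
Conditions: LiOH·H2O, THF/MeOH/H2O, 40 °C; then 1 M HCl to pH 3, 0 °C
Reagents that add atoms: lithium hydroxide, [Li+].[OH-]
Why: Saponification (BAc2 hydrolysis) of a push–pull β-methoxyacrylate, whose donor-substituted β-carbon is a poor Michael acceptor, so hydroxide attacks the ester carbonyl, and brief cold acidification frees the acid without hydrolysing the enol ether.

Step 6
Reactants: 9 (E)-2-(3,4-dimethoxyphenyl)-3-methoxyprop-2-enoic acid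
Product: 10 (E)-2-(3,4-dimethoxyphenyl)-3-methoxyprop-2-enoyl chloride
Conditions: (COCl)2 (1.5 equiv), DMF (cat.), CH2Cl2, 0→23 °C; evaporate, strip with PhMe, use crude
Reagents that add atoms: oxalyl chloride, ClC(=O)C(Cl)=O
Why: Acid chloride formation through the DMF-derived chloroiminium salt (Vilsmeier catalysis) under mild conditions, routine for β-alkoxyacrylic acids, which give isolable acid chlorides.

Step 7
Reactants: 5 3-(3-methylbut-2-enyloxy)cyclohex-2-en-1-one (2.1 equiv; the second equivalent serves as base and is recovered); 10 (E)-2-(3,4-dimethoxyphenyl)-3-methoxyprop-2-enoyl chloride (1.0 equiv)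
Product: 13 3-(3,4-dimethoxyphenyl)-7-(3-methylbut-2-enyloxy)-5,6-dihydro-4H-chromen-4-one, via lithium dienolate 11 (not isolated), via acyl diketone 12 (not isolated)
Conditions: LDA (lithium diisopropylamide, LiN(i-Pr)2, 2.1 equiv), THF, −78 °C; 10, −78 °C; AcOH (1.2 equiv), −78→0 °C; DBU (cat.), 23 °C
Reagents that add atoms: none
Why: LDA at −78 °C removes the α′ proton (C6) of vinylogous ester 5 irreversibly (Stork–Danheiser-type kinetic enolate), and the cross-conjugated lithium dienolate 11 attacks the carbonyl of 10, which has no α-hydrogen and so cannot divert to a ketene, forming the C4–C4a bond of diketone 12 in a Claisen-type C-acylation. The second equivalent of 11 takes up the acidic proton of 12, so the acid chloride is consumed completely and one equivalent of 5 is returned. After buffering with AcOH, DBU regenerates the diketone enolate free of lithium chelation; its ring oxygen adds to the β-methoxy enone carbon (oxa-Michael addition, 6-endo-trig) and methanol is lost, closing the pyranone ring through the O1–C2 bond. The closest known reaction type is the 4-pyranone annulation of ketone enolates with β-alkoxyacryloyl chlorides, combined with the α′-acylation of 3-alkoxycyclohexenone enolates. No stereocentre is formed; the selectivities needed are α′ over γ deprotonation and C over O acylation, both set by the kinetic lithium enolate in THF at −78 °C, and the acylated carbon becomes C4a para to C7, which fixes 7- and not 5-oxygenation. No strong acid is present and the temperature stays at or below 23 °C, so the prenyl enol ether should neither cleave nor undergo Claisen rearrangement.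

Step 8
Reactants: 13 3-(3,4-dimethoxyphenyl)-7-(3-methylbut-2-enyloxy)-5,6-dihydro-4H-chromen-4-one
Product: 14 7-prenyloxy-3',4'-dimethoxyisoflavone (3-(3,4-dimethoxyphenyl)-7-(3-methylbut-2-enyloxy)-4H-chromen-4-one)
Conditions: DDQ (1.05 equiv), dry PhMe, 0→23 °C
Reagents that add atoms: none
Why: DDQ dehydrogenation, in which hydride abstraction from C5 gives a cyclohexadienyl cation stabilised by the oxygens on C7 and C8a (the arenium ion of a resorcinol diether) that loses the C6 proton to aromatise ring A, which should be much faster than oxidation of the prenyl ether with one equivalent of DDQ in a dry non-polar solvent.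

**Compound list**

1 | cyclohexane-1,3-dione | O=C1CCCC(=O)C1 | starting material
2 | 3-chlorocyclohex-2-en-1-one | O=C1C=C(Cl)CCC1 | intermediate
3 | 3-methylbut-2-en-1-ol (prenol) | CC(C)=CCO | starting material
4 | sodium 3-methylbut-2-en-1-olate | CC(C)=CC[O-].[Na+] | intermediate (not isolated)
5 | 3-(3-methylbut-2-enyloxy)cyclohex-2-en-1-one | CC(C)=CCOC1=CC(=O)CCC1 | intermediate
6 | methyl 2-(3,4-dimethoxyphenyl)acetate | COC(=O)Cc1ccc(OC)c(OC)c1 | starting material
7 | methyl 2-(3,4-dimethoxyphenyl)-3-hydroxyprop-2-enoate (drawn as the hydrogen-bonded Z enol; tautomer of the α-formyl ester) | COC(=O)/C(=C\O)c1ccc(OC)c(OC)c1 | intermediate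
8 | methyl (E)-2-(3,4-dimethoxyphenyl)-3-methoxyprop-2-enoate | CO/C=C(/C(=O)OC)c1ccc(OC)c(OC)c1 | intermediate
9 | (E)-2-(3,4-dimethoxyphenyl)-3-methoxyprop-2-enoic acid | CO/C=C(/C(=O)O)c1ccc(OC)c(OC)c1 | intermediate
10 | (E)-2-(3,4-dimethoxyphenyl)-3-methoxyprop-2-enoyl chloride | CO/C=C(/C(Cl)=O)c1ccc(OC)c(OC)c1 | intermediate
11 | lithium 5-(3-methylbut-2-enyloxy)cyclohexa-1,5-dien-1-olate (kinetic α′ enolate of 5) | [Li+].[O-]C1=CCCC(OCC=C(C)C)=C1 | intermediate (not isolated)
12 | 6-[(E)-2-(3,4-dimethoxyphenyl)-3-methoxyprop-2-enoyl]-3-(3-methylbut-2-enyloxy)cyclohex-2-en-1-one (racemic at C6, largely enolised) | CO/C=C(/C(=O)C1CCC(OCC=C(C)C)=CC1=O)c1ccc(OC)c(OC)c1 | intermediate (not isolated)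
13 | 3-(3,4-dimethoxyphenyl)-7-(3-methylbut-2-enyloxy)-5,6-dihydro-4H-chromen-4-one | COc1ccc(C2=COC3=C(CCC(OCC=C(C)C)=C3)C2=O)cc1OC | intermediate
14 | 7-prenyloxy-3',4'-dimethoxyisoflavone | COc1ccc(-c2coc3cc(OCC=C(C)C)ccc3c2=O)cc1OC | target

**Step count**

Total steps: 8. Longest linear sequence: 6 steps (6 → 7 → 8 → 9 → 10 → 13 → 14; steps 3, 4, 5, 6, 7, 8).

**Steps most likely to fail**

1. Step 7. The dienolate may be acylated at oxygen instead of carbon, proton exchange between dienolate and the acidic diketone may stall the conversion, or the methanol set free may exchange with the C7 prenyloxy group during closure. The fallback replaces acylation by aldol addition and oxidation; it sets out from ester 8 and enone 5 and returns at 13. Reduction of 8 with diisobutylaluminium hydride (i-Bu2AlH, CH2Cl2, −78 °C) would give the allylic alcohol (E)-2-(3,4-dimethoxyphenyl)-3-methoxyprop-2-en-1-ol F1. Oxidation with MnO2 in CH2Cl2 would give the aldehyde (E)-2-(3,4-dimethoxyphenyl)-3-methoxyprop-2-enal F2. Addition of dienolate 11 (one equivalent, from 5 and LDA) to F2 at −78 °C is a C-selective aldol reaction whose lithium alkoxide product is not acidic. It would give 6-[(E)-2-(3,4-dimethoxyphenyl)-1-hydroxy-3-methoxyprop-2-enyl]-3-(3-methylbut-2-enyloxy)cyclohex-2-en-1-one F3 as a mixture of diastereomers, whose stereocentres are erased later. Dess–Martin periodinane buffered with NaHCO3 would oxidise F3 to diketone 12, which is closed with catalytic DBU as in step 7 to give 13.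

2. Step 8. DDQ may abstract hydride from the allylic O–CH2 of the prenyl group, so that the ether is lost during the oxidation, or may add to the ring A diene. The fallback avoids a quinone oxidant; it sets out from 13 and returns at 14. Deprotonation of 13 at C6 with LDA (THF, −78 °C) and trapping of the extended enolate with PhSeBr at its α-carbon would give 3-(3,4-dimethoxyphenyl)-7-(3-methylbut-2-enyloxy)-4a-(phenylselanyl)-4a,5-dihydro-4H-chromen-4-one F4 (racemic). Oxidation with H2O2 and pyridine in CH2Cl2 at 0 °C would give the selenoxide 3-(3,4-dimethoxyphenyl)-7-(3-methylbut-2-enyloxy)-4a-(phenylseleninyl)-4a,5-dihydro-4H-chromen-4-one F5, not isolated. Syn-elimination of F5 across C4a–C5 aromatises ring A and gives 14.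

3. Step 6. The acid chloride cannot be purified; the HCl set free may attack the enol ether, and residual HCl or oxalyl chloride would consume the dienolate in step 7. The fallback activates the acid without chloride or mineral acid; it sets out from acid 9 and returns at 13. Carbonyldiimidazole in THF at 23 °C would convert 9 into the acyl imidazole 1-[(E)-2-(3,4-dimethoxyphenyl)-3-methoxyprop-2-enoyl]imidazole F6. This solution is added to dienolate 11 (two equivalents) at −78 °C, where the imidazolide serves as C-acylating agent and gives diketone 12. Closure as in step 7 then gives 13.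

**Further compounds**

F1 | step 7 | (E)-2-(3,4-dimethoxyphenyl)-3-methoxyprop-2-en-1-ol | CO/C=C(/CO)c1ccc(OC)c(OC)c1
F2 | step 7 | (E)-2-(3,4-dimethoxyphenyl)-3-methoxyprop-2-enal | CO/C=C(/C=O)c1ccc(OC)c(OC)c1
F3 | step 7 | 6-[(E)-2-(3,4-dimethoxyphenyl)-1-hydroxy-3-methoxyprop-2-enyl]-3-(3-methylbut-2-enyloxy)cyclohex-2-en-1-one (mixture of diastereomers) | CO/C=C(/C(O)C1CCC(OCC=C(C)C)=CC1=O)c1ccc(OC)c(OC)c1
F4 | step 8 | 3-(3,4-dimethoxyphenyl)-7-(3-methylbut-2-enyloxy)-4a-(phenylselanyl)-4a,5-dihydro-4H-chromen-4-one (racemic) | COc1ccc(C2=COC3=CC(OCC=C(C)C)=CCC3([Se]c4ccccc4)C2=O)cc1OC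
F5 | step 8 | 3-(3,4-dimethoxyphenyl)-7-(3-methylbut-2-enyloxy)-4a-(phenylseleninyl)-4a,5-dihydro-4H-chromen-4-one (not isolated) | COc1ccc(C2=COC3=CC(OCC=C(C)C)=CCC3([Se](=O)c4ccccc4)C2=O)cc1OC
F6 | step 6 | 1-[(E)-2-(3,4-dimethoxyphenyl)-3-methoxyprop-2-enoyl]imidazole | CO/C=C(/C(=O)n1ccnc1)c1ccc(OC)c(OC)c1
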